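## Retrosynthetic overview

1. The ester C–O bond is made last, by acylating the secondary allylic OH of the bicyclic 3a,8-diol with 4-methoxybenzoyl chloride.
2. The seven-membered ring is formed second: ring-closing metathesis closes C6=C7, and the C3a–C4 bond comes from adding a 3-methylbut-3-enyl Grignard reagent to a cyclopentanone, which sets C3a.
3. The key C8–C8a bond is an intermolecular carbonyl allylation of acrolein with a ring-locked, tetrasubstituted allylboronate. It sets C8 and the quaternary C8a and leaves an exocyclic methylene that is cut down to the C3a ketone.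
4. The five-membered ring is formed first, from the chiral pool: (S)-limonene is hydrogenated to (S)-p-menth-1-ene, then ozonolysis and aldol condensation give a cyclopentene carbaldehyde that carries the C3 stereocentre.

Assumption: the SMILES is taken as drawn, i.e. (3R,3aS,8R,8aR) in azulene numbering, with C8a-CH3, C3a-OH and C3-isopropyl mutually cis and C8-O trans to C8a-CH3; the overview and the fallbacks use this numbering.

## Route

Step 1
Reactants: 1 (S)-(−)-limonene
Product: 2 (4S)-1-methyl-4-(propan-2-yl)cyclohex-1-ene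
Conditions: H2 (1 atm), RhCl(PPh3)3 (2 mol %), benzene/EtOH 1:1, rt
Reagents that add atoms: none
Why: Homogeneous catalytic hydrogenation reduces the unhindered 1,1-disubstituted alkene and leaves the trisubstituted ring alkene; the stereocentre is untouched.

Step 2
Reactants: 2 (4S)-1-methyl-4-(propan-2-yl)cyclohex-1-ene
Product: 4 (3S)-6-oxo-3-(propan-2-yl)heptanal, via ozonide 3 (not isolated)
Conditions: O3, CH2Cl2, −78 °C; then Me2S, −78 °C → rt
Reagents that add atoms: ozone, O=[O+][O-]
Why: Ozonolysis (cycloaddition and cycloreversion to the ozonide, then reductive work-up) opens the ring to the keto aldehyde; the stereocentre is remote from both carbonyl groups.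

Step 3
Reactants: 4 (3S)-6-oxo-3-(propan-2-yl)heptanal
Product: 6 (5R)-2-methyl-5-(propan-2-yl)cyclopent-1-ene-1-carbaldehyde, via aldol adduct 5 (not isolated)
Conditions: piperidine (0.2 equiv), AcOH (0.2 equiv), benzene, reflux, Dean–Stark
Reagents that add atoms: none
Why: Amine-catalysed intramolecular aldol condensation (the enamine of the aldehyde attacks the methyl ketone, then dehydration) gives the formylcyclopentene; the stereocentre has no acidifying carbonyl next to it and survives.

Step 4
Reactants: 6 (5R)-2-methyl-5-(propan-2-yl)cyclopent-1-ene-1-carbaldehyde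
Product: 7 [(5R)-2-methyl-5-(propan-2-yl)cyclopent-1-en-1-yl]methanol
Conditions: NaBH4, CeCl3·7H2O, MeOH, 0 °C
Reagents that add atoms: none
Why: Luche reduction delivers hydride 1,2 to the enal and gives the primary allylic alcohol without conjugate reduction.

Step 5
Reactants: 7 [(5R)-2-methyl-5-(propan-2-yl)cyclopent-1-en-1-yl]methanol
Product: 8 [(5R)-2-methyl-5-(propan-2-yl)cyclopent-1-en-1-yl]methyl acetate
Conditions: Ac2O, pyridine, DMAP (cat.), CH2Cl2, rt
Reagents that add atoms: acetic anhydride, CC(=O)OC(C)=O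
Why: DMAP-catalysed acetylation installs the leaving group needed for the palladium step.

Step 6
Reactants: 8 [(5R)-2-methyl-5-(propan-2-yl)cyclopent-1-en-1-yl]methyl acetate
Product: 9 4,4,5,5-tetramethyl-2-{[(5R)-2-methyl-5-(propan-2-yl)cyclopent-1-en-1-yl]methyl}-1,3,2-dioxaborolane
Conditions: B2pin2 (1.1 equiv), Pd2(dba)3 (2.5 mol %), DMSO, 50 °C
Reagents that add atoms: bis(pinacolato)diboron (B2pin2), CC1(C)OB(OC1(C)C)B1OC(C)(C)C(C)(C)O1
Why: Miyaura-type allylic borylation: zerovalent palladium ionises the acetate to a π-allyl complex, and transmetalation with B2pin2 followed by reductive elimination at the primary terminus gives the linear allylboronate with the ring alkene intact.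

Step 7
Reactants: 9 4,4,5,5-tetramethyl-2-{[(5R)-2-methyl-5-(propan-2-yl)cyclopent-1-en-1-yl]methyl}-1,3,2-dioxaborolane; 10 acrolein (3 equiv)
Product: 12 (1R)-1-[(1S,3R)-1-methyl-2-methylidene-3-(propan-2-yl)cyclopentyl]prop-2-en-1-ol, via borate ester 11 (not isolated)
Conditions: Sc(OTf)3 (10 mol %), toluene, −78 → −40 °C; then 1 M aq. NaOH, rt
Reagents that add atoms: none
Why: Lewis-acid-catalysed allylboration (carbonyl allylation through a closed chair transition state) bonds the tetrasubstituted γ-carbon to the aldehyde on the ring face opposite the isopropyl group, which sets the quaternary centre (1S), while the equatorial vinyl group and the ring-locked alkene geometry (CH3 cis to CH2B, hence axial) set the carbinol centre (1R).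

Step 8
Reactants: 12 (1R)-1-[(1S,3R)-1-methyl-2-methylidene-3-(propan-2-yl)cyclopentyl]prop-2-en-1-ol
Product: 13 tert-butyl(dimethyl){[(1R)-1-[(1S,3R)-1-methyl-2-methylidene-3-(propan-2-yl)cyclopentyl]prop-2-en-1-yl]oxy}silane
Conditions: TBSOTf, 2,6-lutidine, CH2Cl2, −78 → 0 °C
Reagents that add atoms: tert-butyldimethylsilyl trifluoromethanesulfonate (TBSOTf), CC(C)(C)[Si](C)(C)OS(=O)(=O)C(F)(F)F
Why: Silylation with the reactive silyl triflate protects the hindered secondary alcohol, which blocks retro-aldol cleavage once the ketone is unveiled and deactivates the vinyl group toward the peracid.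

Step 9
Reactants: 13 tert-butyl(dimethyl){[(1R)-1-[(1S,3R)-1-methyl-2-methylidene-3-(propan-2-yl)cyclopentyl]prop-2-en-1-yl]oxy}silane
Product: 14 tert-butyl(dimethyl){[(1R)-1-[(4R,7R)-4-methyl-7-(propan-2-yl)-1-oxaspiro[2.4]heptan-4-yl]prop-2-en-1-yl]oxy}silane (both spiro epimers)
Conditions: mCPBA (1.1 equiv), NaHCO3, CH2Cl2, 0 °C
Reagents that add atoms: mCPBA, OOC(=O)c1cccc(Cl)c1
Why: Prilezhaev epoxidation is chemoselective for the electron-richer 1,1-disubstituted exocyclic alkene over the monosubstituted vinyl group bearing the allylic silyloxy group; the new spiro centre is destroyed in the next step, so its configuration does not matter.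

Step 10
Reactants: 14 tert-butyl(dimethyl){[(1R)-1-[(4R,7R)-4-methyl-7-(propan-2-yl)-1-oxaspiro[2.4]heptan-4-yl]prop-2-en-1-yl]oxy}silane
Product: 16 (2R,5R)-2-[(1R)-1-{[tert-butyl(dimethyl)silyl]oxy}prop-2-en-1-yl]-2-methyl-5-(propan-2-yl)cyclopentan-1-one, via diol 15 (not isolated)
Conditions: H5IO6 (1.5 equiv), THF/H2O 4:1, 0 °C → rt
Reagents that add atoms: water, O
Why: Acid-mediated epoxide hydrolysis to the 1,2-diol followed by periodate glycol cleavage (Malaprade reaction) removes the CH2 carbon as formaldehyde and leaves the ring ketone from both epoxide epimers; the α-centre C5 is not disturbed under these cold, mildly acidic conditions and has the isopropyl group trans to the larger C2 substituent in any case.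

Step 11
Reactants: 17 4-bromo-2-methylbut-1-ene
Product: 18 (3-methylbut-3-en-1-yl)magnesium bromide (titrated THF solution)
Conditions: Mg turnings, THF, 25–40 °C
Reagents that add atoms: magnesium, [Mg]
Why: Grignard formation by insertion of magnesium into the primary C–Br bond; the homoallylic reagent does not rearrange.

Step 12
Reactants: 16 (2R,5R)-2-[(1R)-1-{[tert-butyl(dimethyl)silyl]oxy}prop-2-en-1-yl]-2-methyl-5-(propan-2-yl)cyclopentan-1-one; 18 (3-methylbut-3-en-1-yl)magnesium bromide (1.5 equiv)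
Product: 19 (1S,2R,5R)-2-[(1R)-1-{[tert-butyl(dimethyl)silyl]oxy}prop-2-en-1-yl]-2-methyl-1-(3-methylbut-3-en-1-yl)-5-(propan-2-yl)cyclopentan-1-ol
Conditions: LaCl3·2LiCl (1.0 equiv), THF, −20 → 0 °C; then H2O
Reagents that add atoms: none
Why: Lanthanum-promoted Grignard 1,2-addition (enolisation and β-hydride reduction suppressed) is expected to occur on the carbonyl face opposite the cis-disposed C5 isopropyl and C2 methyl groups, giving the (1S) tertiary alcohol with the two alkenyl chains cis; the minor C1 epimer is removed by chromatography.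

Step 13
Reactants: 19 (1S,2R,5R)-2-[(1R)-1-{[tert-butyl(dimethyl)silyl]oxy}prop-2-en-1-yl]-2-methyl-1-(3-methylbut-3-en-1-yl)-5-(propan-2-yl)cyclopentan-1-ol
Product: 20 (1S,2R,5R)-2-[(1R)-1-hydroxyprop-2-en-1-yl]-2-methyl-1-(3-methylbut-3-en-1-yl)-5-(propan-2-yl)cyclopentan-1-ol
Conditions: Bu4NF (TBAF), THF, rt → 45 °C
Reagents that add atoms: none
Why: Fluoride-induced desilylation frees the secondary allylic alcohol without touching the alkenes or the tertiary alcohol.

Step 14
Reactants: 20 (1S,2R,5R)-2-[(1R)-1-hydroxyprop-2-en-1-yl]-2-methyl-1-(3-methylbut-3-en-1-yl)-5-(propan-2-yl)cyclopentan-1-ol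
Product: 21 (3R,3aS,8R,8aR)-6,8a-dimethyl-3-(propan-2-yl)-2,3,4,5,8,8a-hexahydroazulene-3a,8(1H)-diol
Conditions: second-generation Grubbs catalyst RuCl2(=CHPh)(H2IMes)(PCy3) (5 mol %), 1,4-benzoquinone (10 mol %), CH2Cl2 (0.005 M), 40 °C
Reagents that add atoms: none
Why: Ring-closing olefin metathesis of the cis-disposed vinyl and 1,1-disubstituted alkenes closes the seven-membered ring as the trisubstituted cycloheptene with loss of ethene, the free allylic hydroxyl speeding initiation and benzoquinone suppressing ruthenium hydride isomerisation; no stereocentre is touched.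

Step 15
Reactants: 21 (3R,3aS,8R,8aR)-6,8a-dimethyl-3-(propan-2-yl)-2,3,4,5,8,8a-hexahydroazulene-3a,8(1H)-diol; 22 4-methoxybenzoyl chloride (1.5 equiv)
Product: 23 (3R,3aS,8R,8aR)-3a-hydroxy-6,8a-dimethyl-3-(propan-2-yl)-1,2,3,3a,4,5,8,8a-octahydroazulen-8-yl 4-methoxybenzoate
Conditions: Et3N, DMAP (0.2 equiv), CH2Cl2, 0 °C → rt
Reagents that add atoms: none
Why: DMAP-catalysed acylation (nucleophilic catalysis via the acylpyridinium ion) esterifies only the secondary allylic hydroxyl, the tertiary ring-fusion hydroxyl being too hindered; C8 keeps its configuration because its C–O bond is not broken.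

## Compound list

1 | (S)-(−)-limonene, (4S)-1-methyl-4-(prop-1-en-2-yl)cyclohex-1-ene | CC1=CC[C@@H](C(C)=C)CC1 | starting material
2 | (4S)-1-methyl-4-(propan-2-yl)cyclohex-1-ene, (S)-p-menth-1-ene | CC1=CC[C@@H](C(C)C)CC1 | intermediate
3 | (4S)-1-methyl-4-(propan-2-yl)-7,8,9-trioxabicyclo[4.2.1]nonane (ozonide, bridgeheads undefined, not isolated) | CC12CC[C@H](C(C)C)CC(OO1)O2 | intermediate
4 | (3S)-6-oxo-3-(propan-2-yl)heptanal | O=CC[C@@H](C(C)C)CCC(C)=O | intermediate
5 | (5R)-2-hydroxy-2-methyl-5-(propan-2-yl)cyclopentane-1-carbaldehyde (aldol adduct, C1 and C2 undefined, not isolated) | O=CC1[C@@H](C(C)C)CCC1(C)O | intermediate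
6 | (5R)-2-methyl-5-(propan-2-yl)cyclopent-1-ene-1-carbaldehyde | CC1=C(C=O)[C@@H](C(C)C)CC1 | intermediate
7 | [(5R)-2-methyl-5-(propan-2-yl)cyclopent-1-en-1-yl]methanol | CC1=C(CO)[C@@H](C(C)C)CC1 | intermediate
8 | [(5R)-2-methyl-5-(propan-2-yl)cyclopent-1-en-1-yl]methyl acetate | CC1=C(COC(C)=O)[C@@H](C(C)C)CC1 | intermediate
9 | 4,4,5,5-tetramethyl-2-{[(5R)-2-methyl-5-(propan-2-yl)cyclopent-1-en-1-yl]methyl}-1,3,2-dioxaborolane | CC1=C(CB2OC(C)(C)C(C)(C)O2)[C@@H](C(C)C)CC1 | intermediate
10 | acrolein (prop-2-enal) | C=CC=O | starting material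
11 | 4,4,5,5-tetramethyl-2-{[(1R)-1-[(1S,3R)-1-methyl-2-methylidene-3-(propan-2-yl)cyclopentyl]prop-2-en-1-yl]oxy}-1,3,2-dioxaborolane (borate ester, not isolated) | C=C[C@@H](OB2OC(C)(C)C(C)(C)O2)[C@@]1(C)CC[C@H](C(C)C)C1=C | intermediate
12 | (1R)-1-[(1S,3R)-1-methyl-2-methylidene-3-(propan-2-yl)cyclopentyl]prop-2-en-1-ol | C=C[C@@H](O)[C@@]1(C)CC[C@H](C(C)C)C1=C | intermediate
13 | tert-butyl(dimethyl){[(1R)-1-[(1S,3R)-1-methyl-2-methylidene-3-(propan-2-yl)cyclopentyl]prop-2-en-1-yl]oxy}silane | C=C[C@@H](O[Si](C)(C)C(C)(C)C)[C@@]1(C)CC[C@H](C(C)C)C1=C | intermediate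
14 | tert-butyl(dimethyl){[(1R)-1-[(4R,7R)-4-methyl-7-(propan-2-yl)-1-oxaspiro[2.4]heptan-4-yl]prop-2-en-1-yl]oxy}silane (both spiro epimers) | C=C[C@@H](O[Si](C)(C)C(C)(C)C)[C@@]1(C)CC[C@H](C(C)C)C12CO2 | intermediate
15 | (2R,5R)-2-[(1R)-1-{[tert-butyl(dimethyl)silyl]oxy}prop-2-en-1-yl]-1-(hydroxymethyl)-2-methyl-5-(propan-2-yl)cyclopentan-1-ol (C1 epimers, not isolated) | C=C[C@@H](O[Si](C)(C)C(C)(C)C)[C@@]1(C)CC[C@H](C(C)C)C1(O)CO | intermediate
16 | (2R,5R)-2-[(1R)-1-{[tert-butyl(dimethyl)silyl]oxy}prop-2-en-1-yl]-2-methyl-5-(propan-2-yl)cyclopentan-1-one | C=C[C@@H](O[Si](C)(C)C(C)(C)C)[C@@]1(C)CC[C@H](C(C)C)C1=O | intermediate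
17 | 4-bromo-2-methylbut-1-ene | C=C(C)CCBr | starting material
18 | (3-methylbut-3-en-1-yl)magnesium bromide | C=C(C)CC[Mg]Br | intermediate
19 | (1S,2R,5R)-2-[(1R)-1-{[tert-butyl(dimethyl)silyl]oxy}prop-2-en-1-yl]-2-methyl-1-(3-methylbut-3-en-1-yl)-5-(propan-2-yl)cyclopentan-1-ol | C=C[C@@H](O[Si](C)(C)C(C)(C)C)[C@@]1(C)CC[C@H](C(C)C)[C@@]1(O)CCC(C)=C | intermediate
20 | (1S,2R,5R)-2-[(1R)-1-hydroxyprop-2-en-1-yl]-2-methyl-1-(3-methylbut-3-en-1-yl)-5-(propan-2-yl)cyclopentan-1-ol | C=C[C@@H](O)[C@@]1(C)CC[C@H](C(C)C)[C@@]1(O)CCC(C)=C | intermediate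
21 | (3R,3aS,8R,8aR)-6,8a-dimethyl-3-(propan-2-yl)-2,3,4,5,8,8a-hexahydroazulene-3a,8(1H)-diol | O[C@@H]1C=C(C)CC[C@]2(O)[C@@H](C(C)C)CC[C@]12C | intermediate
22 | 4-methoxybenzoyl chloride | COc1ccc(C(=O)Cl)cc1 | starting material
23 | (3R,3aS,8R,8aR)-3a-hydroxy-6,8a-dimethyl-3-(propan-2-yl)-1,2,3,3a,4,5,8,8a-octahydroazulen-8-yl 4-methoxybenzoate | COc1ccc(C(=O)O[C@@H]2C=C(C)CC[C@]3(O)[C@@H](C(C)C)CC[C@]23C)cc1 | target

## Step count and risks

Total step count: 15. Longest linear sequence: 14 steps (steps 1–10 and 12–15, from 1 to 23); step 11 is a one-step side branch that prepares Grignard reagent 18.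

The three steps most likely to fail:

Step 7 (key allylboration). The congested tetrasubstituted boronate may react slowly or with imperfect control at the carbinol centre, and it depends on step 6 working. The fallback sets out from 7 and comes back at 12. Appel bromination of 7 (CBr4, PPh3, CH2Cl2, 0 °C) gives (3R)-2-(bromomethyl)-1-methyl-3-(propan-2-yl)cyclopent-1-ene F1. Treating F1 with CrCl2 (2.5 equiv) in THF at 0 °C in the presence of acrolein 10 (Nozaki–Hiyama allylation) forms the transient {[(5R)-2-methyl-5-(propan-2-yl)cyclopent-1-en-1-yl]methyl}chromium dichloride F2. F2 adds through its tetrasubstituted γ-carbon in the same chair arrangement, anti to the isopropyl group, and aqueous work-up gives 12. This replaces the isolated boronate by an organochromium reagent made and consumed in one flask and bypasses steps 5 and 6.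

Step 10 (epoxide to ketone). The acidic opening next to a quaternary carbon could rearrange, or the silyl ether could suffer. The fallback sets out from 13 and comes back at 16, skipping steps 9 and 10. Ozone in CH2Cl2 at −78 °C, dosed to the end point of Sudan Red 7B, cleaves the electron-richer exocyclic alkene to tert-butyl(dimethyl){[(1R)-1-[(6R,9R)-6-methyl-9-(propan-2-yl)-1,2,4-trioxaspiro[4.4]nonan-6-yl]prop-2-en-1-yl]oxy}silane F3. Me2S reduces F3 in the same flask to 16, with no acid and no epoxide involved.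

Step 12 (facial selectivity at the ketone). The Grignard reagent may prefer the other carbonyl face and give mainly the C1 epimer. The fallback sets out from 14 and comes back at 19. If that face is the open one, the peracid of step 9 will have used the same face of the alkene, which is the face needed here. The major epoxide, tert-butyl(dimethyl){[(1R)-1-[(3S,4R,7R)-4-methyl-7-(propan-2-yl)-1-oxaspiro[2.4]heptan-4-yl]prop-2-en-1-yl]oxy}silane F4, is separated from 14 by chromatography. F4 is opened at its CH2 terminus with 2-methylallylmagnesium chloride (CuI 10 mol %, THF, −30 °C), forming the C4–C5 bond instead of C3a–C4 and giving 19 directly. The two approaches need opposite open faces, so one of them should deliver 19.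

## Further compounds

F1 | step 7 | (3R)-2-(bromomethyl)-1-methyl-3-(propan-2-yl)cyclopent-1-ene | CC1=C(CBr)[C@@H](C(C)C)CC1
F2 | step 7 | {[(5R)-2-methyl-5-(propan-2-yl)cyclopent-1-en-1-yl]methyl}chromium dichloride | CC1=C(C[Cr](Cl)Cl)[C@@H](C(C)C)CC1
F3 | step 10 | tert-butyl(dimethyl){[(1R)-1-[(6R,9R)-6-methyl-9-(propan-2-yl)-1,2,4-trioxaspiro[4.4]nonan-6-yl]prop-2-en-1-yl]oxy}silane (spiro centre undefined) | C=C[C@@H](O[Si](C)(C)C(C)(C)C)[C@@]1(C)CC[C@H](C(C)C)C12OCOO2
F4 | step 12 | tert-butyl(dimethyl){[(1R)-1-[(3S,4R,7R)-4-methyl-7-(propan-2-yl)-1-oxaspiro[2.4]heptan-4-yl]prop-2-en-1-yl]oxy}silane | C=C[C@@H](O[Si](C)(C)C(C)(C)C)[C@@]1(C)CC[C@H](C(C)C)[C@@]12CO2
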